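**Retrosynthetic overview**

1. Working locants: C1 is the ring carbon with the exocyclic methylene (C1′); then C2, C3, C4=C5(CH3), C6, C7, C8 (isopropenyl), C9 (OAc), C10=C11 (C11 carries C11′H2OAc), C12, C13, C14 (OH).
2. Target ⇐ reagent-controlled reduction of a 14-membered 2-methylene ketone (sets C14) ⇐ ring closure at C14–C1 by alkyne hydroacylation, in which the C14 aldehyde acts as an acyl anion equivalent toward C1 of a terminal alkyne. This is the only ring, formed in step 11.
3. Seco alkynal ⇐ C8–C9 bond by catalytic asymmetric chromium-mediated allylation of a C9–C14 enal with a C1–C8 allylic bromide (sets C8 and C9).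
4. Enal ⇐ but-2-yne-1,4-diol (directed hydroalumination–iodination fixes C10=C11) plus a propanal homoenolate zinc reagent (C11–C12 bond; brings C14 as a masked aldehyde).
5. Allylic bromide ⇐ (E)-geranylacetone (methyl ketone → terminal alkyne, E-selective allylic oxidation, bromination).

Assumption: geranylacetone is bought as its pure (5E) isomer; systematic names below use IUPAC locants, the discussion uses the working locants of line 1.

**Route**

Step 1
Reactants: 1 but-2-yne-1,4-diol
Product: 3 4-{[tert-butyl(dimethyl)silyl]oxy}but-2-yn-1-ol, via sodium monoalkoxide 2 (not isolated)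
Conditions: NaH (1.0 equiv), THF, 0 °C to rt; then TBSCl (1.0 equiv), rt
Reagents that add atoms: tert-butyl(chloro)dimethylsilane, CC(C)(C)[Si](C)(C)Cl
Why: Mono-silylation of a symmetrical diol through its sparingly soluble monosodium salt (silyl ether protection) leaves one free hydroxyl to direct the next step.

Step 2
Reactants: 3 4-{[tert-butyl(dimethyl)silyl]oxy}but-2-yn-1-ol
Product: 5 (2Z)-4-{[tert-butyl(dimethyl)silyl]oxy}-3-iodobut-2-en-1-ol, via cyclic alkenylalanate 4 (not isolated)
Conditions: NaAlH2(OCH2CH2OMe)2, THF, 0 °C; then I2, THF, -78 °C; aq. potassium sodium tartrate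
Reagents that add atoms: iodine, II
Why: Hydroxyl-directed trans-hydroalumination of the propargylic alcohol and iodinolysis of the alkenyl–aluminium bond with retention put iodine on C11 cis to the CH2OH carbon, which fixes the C10=C11 geometry of the target.

Step 3
Reactants: 5 (2Z)-4-{[tert-butyl(dimethyl)silyl]oxy}-3-iodobut-2-en-1-ol, 6 [2-(1,3-dioxolan-2-yl)ethyl]zinc bromide
Product: 7 (2E)-3-({[tert-butyl(dimethyl)silyl]oxy}methyl)-5-(1,3-dioxolan-2-yl)pent-2-en-1-ol
Conditions: 6 (2.5 equiv, 0.5 M in THF), Pd(PPh3)4 (5 mol %), THF, 45 °C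
Reagents that add atoms: none
Why: Negishi sp2–sp3 cross-coupling with retention of alkene geometry, in which the zinc reagent is a propanal homoenolate equivalent, so that C12 (normally the electrophilic beta carbon of an enal) is joined as a nucleophile to the electrophilic iodoalkene carbon C11 and C14 arrives as a masked aldehyde.

Step 4
Reactants: 7 (2E)-3-({[tert-butyl(dimethyl)silyl]oxy}methyl)-5-(1,3-dioxolan-2-yl)pent-2-en-1-ol
Product: 8 (2E)-3-({[tert-butyl(dimethyl)silyl]oxy}methyl)-5-(1,3-dioxolan-2-yl)pent-2-enal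
Conditions: activated MnO2 (excess), CH2Cl2, rt
Reagents that add atoms: none
Why: Chemoselective MnO2 oxidation of the primary allylic alcohol gives the enal under neutral conditions that leave the silyl ether, the acetal and the alkene geometry untouched.

Step 5
Reactants: 9 (5E)-6,10-dimethylundeca-5,9-dien-2-one
Product: 11 (5E)-6,10-dimethylundeca-5,9-dien-1-yne, via enol phosphate 10 (not isolated)
Conditions: LiN(i-Pr)2 (1.1 equiv), THF, -78 °C; ClP(O)(OEt)2; then LiN(i-Pr)2 (2.3 equiv), -78 °C to rt; aq. NH4Cl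
Reagents that add atoms: none
Why: Kinetic enolisation at the methyl group, O-phosphorylation and base-induced elimination of the enol phosphate (Negishi methyl ketone to terminal alkyne protocol) turn the acetyl group into the C1≡C1′ alkyne without touching the E-trisubstituted alkene.

Step 6
Reactants: 11 (5E)-6,10-dimethylundeca-5,9-dien-1-yne
Product: 12 (2E,6E)-2,6-dimethylundeca-2,6-dien-10-yn-1-ol
Conditions: SeO2 (0.3 equiv), t-BuOOH (2 equiv), salicylic acid (0.1 equiv), CH2Cl2, 0 °C to rt
Reagents that add atoms: tert-butyl hydroperoxide, CC(C)(C)OO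
Why: Catalytic SeO2 allylic oxidation (ene reaction then [2,3]-sigmatropic shift) is selective for the E-methyl group of the terminal trisubstituted alkene and tolerates the alkyne.

Step 7
Reactants: 12 (2E,6E)-2,6-dimethylundeca-2,6-dien-10-yn-1-ol
Product: 13 (5E,9E)-11-bromo-6,10-dimethylundeca-5,9-dien-1-yne
Conditions: CBr4, PPh3, CH2Cl2, -20 to 0 °C
Reagents that add atoms: carbon tetrabromide, BrC(Br)(Br)Br
Why: Appel bromination converts the primary allylic alcohol into the bromide under neutral conditions without allylic transposition.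

Step 8
Reactants: 13 (5E,9E)-11-bromo-6,10-dimethylundeca-5,9-dien-1-yne, 8 (2E)-3-({[tert-butyl(dimethyl)silyl]oxy}methyl)-5-(1,3-dioxolan-2-yl)pent-2-enal
Product: 15 (2E,4S,5R,8E)-2-[2-(1,3-dioxolan-2-yl)ethyl]-8-methyl-5-(prop-1-en-2-yl)trideca-2,8-dien-12-yne-1,4-diol, via bis-silyl ether 14 (not isolated)
Conditions: CrCl2 (10 mol %), chiral 1,8-bis(4-isopropyl-4,5-dihydrooxazol-2-yl)-3,6-diphenyl-9H-carbazole ligand (12 mol %, antipode that gives Re-face addition), Mn powder, Me3SiCl, i-Pr2NEt (30 mol %), THF, 0 °C to rt; then Bu4NF (3 equiv), THF, rt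
Reagents that add atoms: none
Why: Catalytic asymmetric Nozaki–Hiyama–Kishi allylation in which the E-allylchromium adds through its gamma carbon (C8) in a chair transition state to give the anti C8/C9 homoallylic alcohol with the isopropenyl group formed in place, the ligand directs attack to the Re face of the enal (9S and therefore 8R), and fluoride then removes both silyl groups.

Step 9
Reactants: 15 (2E,4S,5R,8E)-2-[2-(1,3-dioxolan-2-yl)ethyl]-8-methyl-5-(prop-1-en-2-yl)trideca-2,8-dien-12-yne-1,4-diol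
Product: 16 (2E,4S,5R,8E)-2-[2-(1,3-dioxolan-2-yl)ethyl]-8-methyl-5-(prop-1-en-2-yl)trideca-2,8-dien-12-yne-1,4-diyl diacetate
Conditions: Ac2O, pyridine, DMAP (cat.), CH2Cl2, 0 °C to rt
Reagents that add atoms: acetic anhydride, CC(=O)OC(C)=O
Why: DMAP-catalysed acetylation esterifies the primary and the hindered secondary allylic alcohol, so both acetates of the target are in place before the C14 oxygen exists.

Step 10
Reactants: 16 (2E,4S,5R,8E)-2-[2-(1,3-dioxolan-2-yl)ethyl]-8-methyl-5-(prop-1-en-2-yl)trideca-2,8-dien-12-yne-1,4-diyl diacetate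
Product: 17 (2E,4S,5R,8E)-8-methyl-2-(3-oxopropyl)-5-(prop-1-en-2-yl)trideca-2,8-dien-12-yne-1,4-diyl diacetate
Conditions: PPTS (0.2 equiv), acetone/H2O (9:1), 55 °C
Reagents that add atoms: water, O
Why: Mild acid-catalysed acetal hydrolysis frees the C14 aldehyde without ionising the allylic acetates.

Step 11
Reactants: 17 (2E,4S,5R,8E)-8-methyl-2-(3-oxopropyl)-5-(prop-1-en-2-yl)trideca-2,8-dien-12-yne-1,4-diyl diacetate
Product: 20 [(1E,3S,4R,7E)-3-(acetyloxy)-7-methyl-11-methylidene-12-oxo-4-(prop-1-en-2-yl)cyclotetradeca-1,7-dien-1-yl]methyl acetate, via aldimine 18 (not isolated), via macrocyclic ketimine 19 (not isolated)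
Conditions: RhCl(PPh3)3 (20 mol %), 2-amino-3-methylpyridine (1 equiv), PhCO2H (0.5 equiv), toluene, 100 °C, slow addition of 17 (final 1 mM); then wet silica gel
Reagents that add atoms: none
Why: Proposed new method: condensation with 2-amino-3-methylpyridine gives an aldimine whose C–H bond adds to rhodium under pyridine chelation, so that C14 becomes an iminoacyl–rhodium hydride (a catalytic acyl anion equivalent) that hydrometalates the tethered terminal alkyne with hydride to C1′ and rhodium to C1, forms the C14–C1 bond by reductive elimination and is hydrolysed to the 2-methylene ketone; the closest known reaction is the intermolecular chelation-assisted rhodium-catalysed hydroacylation of 1-alkynes with aldehydes, which gives branched 1,1-disubstituted enones, here run at high dilution as a 14-membered ring closure.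

Step 12
Reactants: 20 [(1E,3S,4R,7E)-3-(acetyloxy)-7-methyl-11-methylidene-12-oxo-4-(prop-1-en-2-yl)cyclotetradeca-1,7-dien-1-yl]methyl acetate
Product: 21 [(1E,3S,4R,7E,12R)-3-(acetyloxy)-12-hydroxy-7-methyl-11-methylidene-4-(prop-1-en-2-yl)cyclotetradeca-1,7-dien-1-yl]methyl acetate
Conditions: (S)-2-methyl-CBS-oxazaborolidine (0.5 equiv), catecholborane (1.5 equiv), toluene, -78 °C
Reagents that add atoms: none
Why: Corey–Bakshi–Shibata reduction gives clean 1,2-reduction of the enone, and the (S)-oxazaborolidine delivers hydride to the Si face of a ketone whose larger group is the alpha-branched alkenyl carbon C1, which sets the carbinol centre as R under reagent control.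

**Compound list**

1 | but-2-yne-1,4-diol | OCC#CCO | starting material
2 | sodium 4-hydroxybut-2-yn-1-olate | [Na+].[O-]CC#CCO | intermediate
3 | 4-{[tert-butyl(dimethyl)silyl]oxy}but-2-yn-1-ol | OCC#CCO[Si](C)(C)C(C)(C)C | intermediate
4 | sodium 3-({[tert-butyl(dimethyl)silyl]oxy}methyl)-2,2-bis(2-methoxyethoxy)-2,5-dihydro-1,2-oxaluminol-2-uide (cyclic alkenylalanate) | [Na+].COCCO[Al-]1(OCCOC)OCC=C1CO[Si](C)(C)C(C)(C)C | intermediate
5 | (2Z)-4-{[tert-butyl(dimethyl)silyl]oxy}-3-iodobut-2-en-1-ol | OC/C=C(\I)CO[Si](C)(C)C(C)(C)C | intermediate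
6 | [2-(1,3-dioxolan-2-yl)ethyl]zinc bromide | Br[Zn]CCC1OCCO1 | starting material
7 | (2E)-3-({[tert-butyl(dimethyl)silyl]oxy}methyl)-5-(1,3-dioxolan-2-yl)pent-2-en-1-ol | OC/C=C(/CO[Si](C)(C)C(C)(C)C)CCC1OCCO1 | intermediate
8 | (2E)-3-({[tert-butyl(dimethyl)silyl]oxy}methyl)-5-(1,3-dioxolan-2-yl)pent-2-enal | O=C/C=C(/CO[Si](C)(C)C(C)(C)C)CCC1OCCO1 | intermediate
9 | (5E)-6,10-dimethylundeca-5,9-dien-2-one ((E)-geranylacetone) | CC(=O)CC/C=C(\C)CCC=C(C)C | starting material
10 | diethyl (5E)-6,10-dimethylundeca-1,5,9-trien-2-yl phosphate | C=C(OP(=O)(OCC)OCC)CC/C=C(\C)CCC=C(C)C | intermediate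
11 | (5E)-6,10-dimethylundeca-5,9-dien-1-yne | C#CCC/C=C(\C)CCC=C(C)C | intermediate
12 | (2E,6E)-2,6-dimethylundeca-2,6-dien-10-yn-1-ol | OC/C(C)=C/CC/C(C)=C/CCC#C | intermediate
13 | (5E,9E)-11-bromo-6,10-dimethylundeca-5,9-dien-1-yne | BrC/C(C)=C/CC/C(C)=C/CCC#C | intermediate
14 | tert-butyl({(2E,4S,5R,8E)-2-[2-(1,3-dioxolan-2-yl)ethyl]-8-methyl-5-(prop-1-en-2-yl)-4-[(trimethylsilyl)oxy]trideca-2,8-dien-12-yn-1-yl}oxy)dimethylsilane | C#CCC/C=C(\C)CC[C@H](C(=C)C)[C@@H](O[Si](C)(C)C)/C=C(/CO[Si](C)(C)C(C)(C)C)CCC1OCCO1 | intermediate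
15 | (2E,4S,5R,8E)-2-[2-(1,3-dioxolan-2-yl)ethyl]-8-methyl-5-(prop-1-en-2-yl)trideca-2,8-dien-12-yne-1,4-diol | C#CCC/C=C(\C)CC[C@H](C(=C)C)[C@@H](O)/C=C(/CO)CCC1OCCO1 | intermediate
16 | (2E,4S,5R,8E)-2-[2-(1,3-dioxolan-2-yl)ethyl]-8-methyl-5-(prop-1-en-2-yl)trideca-2,8-dien-12-yne-1,4-diyl diacetate | C#CCC/C=C(\C)CC[C@H](C(=C)C)[C@@H](OC(C)=O)/C=C(/COC(C)=O)CCC1OCCO1 | intermediate
17 | (2E,4S,5R,8E)-8-methyl-2-(3-oxopropyl)-5-(prop-1-en-2-yl)trideca-2,8-dien-12-yne-1,4-diyl diacetate | C#CCC/C=C(\C)CC[C@H](C(=C)C)[C@@H](OC(C)=O)/C=C(/COC(C)=O)CCC=O | intermediate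
18 | (2E,4S,5R,8E)-8-methyl-2-{3-[(3-methylpyridin-2-yl)imino]propyl}-5-(prop-1-en-2-yl)trideca-2,8-dien-12-yne-1,4-diyl diacetate | C#CCC/C=C(\C)CC[C@H](C(=C)C)[C@@H](OC(C)=O)/C=C(/COC(C)=O)CC/C=N/c1ncccc1C | intermediate
19 | [(1E,3S,4R,7E)-3-(acetyloxy)-7-methyl-11-methylidene-12-[(3-methylpyridin-2-yl)imino]-4-(prop-1-en-2-yl)cyclotetradeca-1,7-dien-1-yl]methyl acetate | C=C1CC/C=C(\C)CC[C@H](C(=C)C)[C@@H](OC(C)=O)/C=C(/COC(C)=O)CCC1=Nc2ncccc2C | intermediate
20 | [(1E,3S,4R,7E)-3-(acetyloxy)-7-methyl-11-methylidene-12-oxo-4-(prop-1-en-2-yl)cyclotetradeca-1,7-dien-1-yl]methyl acetate | C=C1CC/C=C(\C)CC[C@H](C(=C)C)[C@@H](OC(C)=O)/C=C(/COC(C)=O)CCC1=O | intermediate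
21 | [(1E,3S,4R,7E,12R)-3-(acetyloxy)-12-hydroxy-7-methyl-11-methylidene-4-(prop-1-en-2-yl)cyclotetradeca-1,7-dien-1-yl]methyl acetate | C=C1CC/C=C(\C)CC[C@H](C(=C)C)[C@@H](OC(C)=O)/C=C(/COC(C)=O)CC[C@H]1O | target

**Step count and risks**

Total step count: 12. Longest linear sequence: 9 steps (1 → 3 → 5 → 7 → 8 → 15 → 16 → 17 → 20 → 21).

Steps most likely to fail:

Step 11 (ring-closing hydroacylation). The risks are oligomerisation, the 15-membered linear enone, and rhodium hydride isomerisation of the isopropenyl group. The fallback sets out from seco alkynal 17 and closes the same bond by a different mechanism, a nickel-catalysed reductive alkyne–aldehyde coupling (Ni(cod)2, the bulky carbene 1,3-bis(2,6-diisopropylphenyl)imidazol-2-ylidene, Et3SiH, THF, high dilution). Oxidative cyclisation to an oxanickelacycle and silane sigma-bond metathesis give the macrocyclic triethylsilyl ether F1 as a mixture of carbinol epimers, with the bulky ligand steering bond formation to the internal alkyne carbon. HF·pyridine then gives the epimeric allylic alcohols F2, and MnO2 oxidises this mixture to enone 20, where the route is rejoined before step 12.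

Step 8 (asymmetric chromium allylation). Ligand control is unproven for a gamma-substituted 2-methylallyl bromide with a beta,beta-disubstituted enal. The fallback sets out from bromide 13, which is borylated (B2pin2, Pd2(dba)3 cat., toluene, 50 °C) to the linear (E)-allylboronate F3. This adds to enal 8 under chiral phosphoric acid catalysis (the TRIP antipode that gives Re-face addition, toluene, -30 °C) through a closed chair transition state to give the mono-silylated anti alcohol F4. Bu4NF then gives diol 15, where the route is rejoined.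

Step 12 (reagent-controlled reduction). The ring conformation may override the catalyst. The fallback sets out from enone 20: Luche reduction (NaBH4, CeCl3·7H2O, MeOH, -78 °C) gives 21 together with the carbinol epimer F5. The two diastereomers are separated by chromatography, which rejoins the route at 21, and F5 is oxidised back to 20 with MnO2 and recycled.

**Further compounds**

F1 | step 11 | [(1E,3S,4R,7E)-3-(acetyloxy)-7-methyl-11-methylidene-4-(prop-1-en-2-yl)-12-[(triethylsilyl)oxy]cyclotetradeca-1,7-dien-1-yl]methyl acetate (both C12 epimers) | C=C1CC/C=C(\C)CC[C@H](C(=C)C)[C@@H](OC(C)=O)/C=C(/COC(C)=O)CCC1O[Si](CC)(CC)CC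
F2 | step 11 | [(1E,3S,4R,7E)-3-(acetyloxy)-12-hydroxy-7-methyl-11-methylidene-4-(prop-1-en-2-yl)cyclotetradeca-1,7-dien-1-yl]methyl acetate (both C12 epimers) | C=C1CC/C=C(\C)CC[C@H](C(=C)C)[C@@H](OC(C)=O)/C=C(/COC(C)=O)CCC1O
F3 | step 8 | 2-[(2E,6E)-2,6-dimethylundeca-2,6-dien-10-yn-1-yl]-4,4,5,5-tetramethyl-1,3,2-dioxaborolane | CC1(C)OB(C/C(C)=C/CC/C(C)=C/CCC#C)OC1(C)C
F4 | step 8 | (2E,4S,5R,8E)-1-{[tert-butyl(dimethyl)silyl]oxy}-2-[2-(1,3-dioxolan-2-yl)ethyl]-8-methyl-5-(prop-1-en-2-yl)trideca-2,8-dien-12-yn-4-ol | C#CCC/C=C(\C)CC[C@H](C(=C)C)[C@@H](O)/C=C(/CO[Si](C)(C)C(C)(C)C)CCC1OCCO1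
F5 | step 12 | [(1E,3S,4R,7E,12S)-3-(acetyloxy)-12-hydroxy-7-methyl-11-methylidene-4-(prop-1-en-2-yl)cyclotetradeca-1,7-dien-1-yl]methyl acetate | C=C1CC/C=C(\C)CC[C@H](C(=C)C)[C@@H](OC(C)=O)/C=C(/COC(C)=O)CC[C@@H]1O
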